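A small charge of 10 mM starting complex (the alder run) and a larger one of 15 mM (the ash run) must tell me when to take down the next flask.

| flask | starting complex | incoming ligand | leaving ligand | protic impurity | remark | time |
|---|---|---|---|---|---|---|
| alder | 10 mM | 1 equiv | 2 equiv | 2 mM | run made earlier |  |
| ash | 15 mM | 1 equiv | 2 equiv | 2 mM | run made earlier |  |
| flask | 20 mM | 1.00 equiv | 2.00 equiv | 2.00 mM |  | 3.0 d |

- alder (time / h: complex with one exchanged / %, complex with two exchanged / %): 1.00: 7.3, 0; 4.00: 15.8, 1.4; 12.0: 19.5, 4.4; 40.0: 10.5, 7.8
- ash (time / h: complex with one exchanged / %, complex with two exchanged / %): 1.00: 9.8, 1.4; 4.00: 16.9, 4.7; 12.0: 15.9, 8.2; 40.0: 10.5, 8.9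

(readings scatter by 1 percentage point)

- a species is counted by the starting complex in it: one homo dimer counts as two
- on the list of suspects stand: starting complex + incoming ligand <-> leaving ligand + complex with one exchanged; complex with one exchanged + incoming ligand <-> leaving ligand + complex with two exchanged; complex with two exchanged + incoming ligand <-> leaving ligand + complex with three exchanged; protic impurity + starting complex -> quenched substrate; 2 starting complex -> homo dimer; leaving ligand + starting complex -> side product

* the moment within 3.0 d at which there is most complex with one exchanged
* the amount of complex with one exchanged, in percent of the starting complex charged, at that time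
* earliest time at which at least nineteen twentieths of that best amount are there, in d
* latest time at which they still are, in d

1. My decision: I charge the flask as listed and ask whether it should run its whole 3.0 d.

2. The suspects list complex with one exchanged + incoming ligand <-> leaving ligand + complex with two exchanged as reversible. So I ask what end state this step wants. It is a value of the reaction quotient Q = [complex with two exchanged][leaving ligand] / ([complex with one exchanged][incoming ligand]).

3. Neither ligand was read. I take [leaving ligand] at its charge, and [incoming ligand] as its charge minus what the two read complexes hold. That ignores the unread complex with three exchanged and anything else that takes up a ligand, so Q is a rough figure. At 40.0 h, alder gives 2.01 and ash 2.36. I carry their mean, the late quotient 2.19.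

4. The flask has the same equivalents as both runs, and I expect a similar late state. Both runs read 10.5 % of complex with one exchanged at that time, while alder read 19.5 % at 12.0 h. In alder, waiting lost complex with one exchanged.

5. Every suspect is bimolecular, so I scale the highest readings by concentration times time. Ash gives 3.00 h and alder 6.00 h for the flask, and I stop between them.

The forecast says 18.5 % at 0.21 d, with the window from 0.135 d to 0.34 d, and its ground is that, plotted against concentration times time, “both runs fall on nearly one curve”.

The flask gives 18.9 % at 4.52 h, with the window from 0.122 d to 0.291 d.

    starting complex + incoming ligand ⇌ leaving ligand + complex with one exchanged (K = 59.6, k = 8.01 M⁻¹ h⁻¹)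
    complex with one exchanged + incoming ligand ⇌ leaving ligand + complex with two exchanged (K = 3.00, k = 6.62 M⁻¹ h⁻¹)
    complex with two exchanged + incoming ligand ⇌ leaving ligand + complex with three exchanged (K = 2.89, k = 39.6 M⁻¹ h⁻¹)
    protic impurity + starting complex → quenched substrate (k = 53.0 M⁻¹ h⁻¹)
    2 starting complex → homo dimer (k = 0.00401 M⁻¹ h⁻¹)
    leaving ligand + starting complex → side product (k = 7.53 M⁻¹ h⁻¹)

Counted as in step 3, the flask at 3.00 d gives 2.38, against my 2.19. With its ligands as they stand, 52.2 % and 91.2 % of their charges, Q is 3.05. The neighbour flask takes 4.00 equiv of incoming ligand and ends with 64.6 % of that charge and 152 % of the leaving ligand charged. That Q then asks for a ratio of complex with two exchanged to complex with one exchanged of 2.59, and the neighbour holds 2.57. Its complex with one exchanged reaches 30.4 % and ends at 5.63 %.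

The readings stem from a simulated flask with made-up constants; the scatter is artificial.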